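**Retrosynthetic overview**
- Kanzonol V ⇒ open the furan C2–O bond (forward: 5-endo-dig hydroalkoxylation of an ortho-alkynylphenol) ⇒ Sonogashira partners 8-ethynyl-2,2-dimethyl-2H-chromen-5-ol and 4-iodo-6-prenylresorcinol.
- Ethynylchromenol ⇒ 8-bromo-2,2-dimethyl-2H-chromen-5-ol plus a C2 unit.
- Bromochromenol ⇒ 5-bromo-2,4-dihydroxybenzoic acid + prenal. The pyran O–CMe2 bond closes (oxa-6π) on the oxygen next to bromine because the carboxyl group chelates the other oxygen; CO2 is then lost.
- Iodo-prenyl-resorcinol ⇒ 4,6-diiodoresorcinol (one iodine exchanged for prenyl) ⇒ resorcinol.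
- Ring order: both benzene rings are bought; the pyran ring is made first (step 1), the furan ring last (step 5); no protecting groups.

Assumption: the target has no stereocentre and no E/Z-defined double bond, so "single enantiomer" is read as the one achiral structure given.

**Step 1**
Reactants: 1 5-bromo-2,4-dihydroxybenzoic acid
Product: 3 8-bromo-2,2-dimethyl-2H-chromen-5-ol, via chromene acid 2 (not isolated)
Conditions: 3-methylbut-2-enal (2 equiv), Ca(OH)2 (2 equiv), MeOH, 25 °C, 24 h; then AcOH (6 equiv), DMSO–H2O, MeOH distilled off, 120 °C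
Reagents that add atoms: 3-methylbut-2-enal (prenal), CC(C)=CC=O
Why: Proposed new method: a traceless carboxyl-directed chromene annulation. Calcium ties the carboxylate to the neighbouring 2-oxygen in a salicylate chelate, and the only free activated ring carbon (C3, between the two oxygens; C5 carries bromine) adds to the aldehyde. Loss of hydroxide gives the ortho-quinone methide whose carbonyl is the non-chelated 4-oxygen, so oxa-6π electrocyclisation forms the O–CMe2 bond on the oxygen next to bromine and gives acid 2. Acidification and heating then protonate the carbon ipso to CO2H (ortho to OH, para to the ring oxygen) and expel CO2 to leave 3. The closest known reactions are the Ca(OH)2- or amine-mediated Knoevenagel/oxa-6π chromenylation of chelated 2,4-dihydroxyaryl ketones with enals and the thermal protodecarboxylation of β-resorcylic acids; the tandem on a free halo-resorcylic acid is the untested part. No stereocentre is formed.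

**Step 2**
Reactants: 3 8-bromo-2,2-dimethyl-2H-chromen-5-ol
Product: 5 8-ethynyl-2,2-dimethyl-2H-chromen-5-ol, via silylalkyne 4 (not isolated)
Conditions: ethynyltrimethylsilane (1.5 equiv), Pd(PhCN)2Cl2 (3 mol %), P(t-Bu)3·HBF4 (6 mol %), CuI (3 mol %), i-Pr2NH, dioxane, 45 °C; then K2CO3, MeOH, 25 °C
Reagents that add atoms: ethynyltrimethylsilane, C#C[Si](C)(C)C
Why: Sonogashira coupling of the electron-rich aryl bromide (the Pd(PhCN)2Cl2/P(t-Bu)3 system is chosen for such bromides) followed by base-mediated methanolysis of the C–Si bond; the chromene alkene and the free phenol are spectators and no stereocentre is formed.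

**Step 3**
Reactants: 6 benzene-1,3-diol (resorcinol)
Product: 7 4,6-diiodobenzene-1,3-diol
Conditions: ICl (2.1 equiv), Et2O, 0 → 25 °C
Reagents that add atoms: iodine monochloride, ClI
Why: Electrophilic aromatic iodination; each ICl enters a position para to one hydroxyl and ortho to the other (C4 and C6), the C2 position between the hydroxyls being the more hindered one, and no stereocentre is formed.

**Step 4**
Reactants: 7 4,6-diiodobenzene-1,3-diol
Product: 9 4-iodo-6-(3-methylbut-2-en-1-yl)benzene-1,3-diol, via arylmagnesium chloride 8 (not isolated)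
Conditions: MeMgCl (2.0 equiv), LiCl, THF, −30 °C; i-PrMgCl·LiCl (1.1 equiv), −30 → 25 °C; Li2CuCl4 (5 mol %), prenyl bromide (1.3 equiv), −20 → 0 °C; then 1 M HCl, 0 °C
Reagents that add atoms: 1-bromo-3-methylbut-2-ene (prenyl bromide), CC(C)=CCBr
Why: Knochel-type iodine–magnesium exchange on the doubly deprotonated iodophenol (the two iodines are equivalent and the charge built up after one exchange shuts down the second), then Li2CuCl4-catalysed (Kochi-type) SN2 allylic substitution at the primary carbon of prenyl bromide; no stereocentre is formed.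

**Step 5**
Reactants: 5 8-ethynyl-2,2-dimethyl-2H-chromen-5-ol; 9 4-iodo-6-(3-methylbut-2-en-1-yl)benzene-1,3-diol
Product: 11 2-(5-hydroxy-2,2-dimethyl-2H-chromen-8-yl)-5-(3-methylbut-2-en-1-yl)-1-benzofuran-6-ol (kanzonol V), via diarylalkyne 10 (not isolated)
Conditions: PdCl2(PPh3)2 (4 mol %), CuI (8 mol %), Et3N, DMF, degassed, 25 → 70 °C
Reagents that add atoms: none
Why: Sonogashira coupling at the C–I bond followed in the same flask by CuI/Et3N-promoted 5-endo-dig hydroalkoxylation (cycloisomerisation) of alkyne 10 by the one phenol ortho to it, which forms the furan C–O bond; the ortho oxygen of ring B is locked in the pyran, so only one benzofuran can form, and no stereocentre is created.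

**Compound list**
1 | 5-bromo-2,4-dihydroxybenzoic acid | OC(=O)c1cc(Br)c(O)cc1O | starting material
2 | 8-bromo-5-hydroxy-2,2-dimethyl-2H-chromene-6-carboxylic acid | CC1(C)C=Cc2c(O1)c(Br)cc(C(=O)O)c2O | intermediate
3 | 8-bromo-2,2-dimethyl-2H-chromen-5-ol | CC1(C)C=Cc2c(O1)c(Br)ccc2O | intermediate
4 | 2,2-dimethyl-8-[(trimethylsilyl)ethynyl]-2H-chromen-5-ol | CC1(C)C=Cc2c(O1)c(C#C[Si](C)(C)C)ccc2O | intermediate
5 | 8-ethynyl-2,2-dimethyl-2H-chromen-5-ol | CC1(C)C=Cc2c(O1)c(C#C)ccc2O | intermediate
6 | benzene-1,3-diol (resorcinol) | Oc1cccc(O)c1 | starting material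
7 | 4,6-diiodobenzene-1,3-diol | Oc1cc(O)c(I)cc1I | intermediate
8 | [2,4-bis(chloromagnesiooxy)-5-iodophenyl]magnesium chloride | Cl[Mg]Oc1cc(O[Mg]Cl)c(I)cc1[Mg]Cl | intermediate
9 | 4-iodo-6-(3-methylbut-2-en-1-yl)benzene-1,3-diol | CC(C)=CCc1cc(I)c(O)cc1O | intermediate
10 | 4-[(5-hydroxy-2,2-dimethyl-2H-chromen-8-yl)ethynyl]-6-(3-methylbut-2-en-1-yl)benzene-1,3-diol | CC(C)=CCc1cc(C#Cc2ccc(O)c3C=CC(C)(C)Oc23)c(O)cc1O | intermediate
11 | 2-(5-hydroxy-2,2-dimethyl-2H-chromen-8-yl)-5-(3-methylbut-2-en-1-yl)-1-benzofuran-6-ol (kanzonol V) | CC(C)=CCc1cc2cc(-c3ccc(O)c4c3OC(C)(C)C=C4)oc2cc1O | target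

**Step count**
Total steps: 5. Longest linear sequence: 3 (steps 1, 2, 5 or steps 3, 4, 5).

**Steps most likely to fail**

Step 1 (the proposed new method). Acid 1 may lose CO2 before it is annulated, which would give 4-bromoresorcinol and unselective chromenes, or the pyran may close on the chelated oxygen and give the 6-bromo isomer. The fallback uses known chemistry only, sets out from 1 and comes back at 3. Fischer esterification (MeOH, H2SO4) gives methyl 5-bromo-2,4-dihydroxybenzoate F1. Its non-chelated 4-hydroxyl is alkylated with 3-chloro-3-methylbut-1-yne (K2CO3, KI, CuI cat., acetone, reflux) to give methyl 5-bromo-2-hydroxy-4-[(2-methylbut-3-yn-2-yl)oxy]benzoate F2. Aromatic propargyl Claisen rearrangement and ring closure (N,N-diethylaniline, 180 °C) can only go to the free ortho carbon and gives methyl 8-bromo-5-hydroxy-2,2-dimethyl-2H-chromene-6-carboxylate F3. Saponification (KOH, MeOH–H2O, then acid) gives acid 2, which is decarboxylated by heating in DMSO–AcOH to 3.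

Step 4. The exchange may be slow on the electron-rich bis(phenoxide), and O-prenylation or SN2′ attack may compete. The fallback sets out from 7 and comes back at 9. MOMCl and i-Pr2NEt (CH2Cl2) give 1,5-diiodo-2,4-bis(methoxymethoxy)benzene F4. One iodine is exchanged with n-BuLi (1.0 equiv, THF, −78 °C) and the aryllithium is alkylated with prenyl bromide in the presence of CuI (10 mol %) to give 1-iodo-2,4-bis(methoxymethoxy)-5-(3-methylbut-2-en-1-yl)benzene F5. Brief treatment with HCl in MeOH (40 °C) removes both acetals and gives 9.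

Step 5. The unprotected, very electron-rich iodoresorcinol may add slowly to palladium, the alkyne may homocouple, or the cyclisation may stall at 10. The fallback sets out from 5 and 9 and comes back at 11. Ac2O in pyridine converts 5 into 8-ethynyl-2,2-dimethyl-2H-chromen-5-yl acetate F6 and 9 into 4-iodo-6-(3-methylbut-2-en-1-yl)-1,3-phenylene diacetate F7. Sonogashira coupling of these (PdCl2(PPh3)2, CuI, Et3N, THF, 25 °C) gives 4-{[5-(acetyloxy)-2,2-dimethyl-2H-chromen-8-yl]ethynyl}-6-(3-methylbut-2-en-1-yl)-1,3-phenylene diacetate F8. Cs2CO3 in MeOH–DMF at 60 °C then cleaves the three acetates, and the freed ortho-phenoxide closes onto the alkyne (through 10) to give 11.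

**Further compounds**
F1 | step 1 | methyl 5-bromo-2,4-dihydroxybenzoate | COC(=O)c1cc(Br)c(O)cc1O
F2 | step 1 | methyl 5-bromo-2-hydroxy-4-[(2-methylbut-3-yn-2-yl)oxy]benzoate | COC(=O)c1cc(Br)c(OC(C)(C)C#C)cc1O
F3 | step 1 | methyl 8-bromo-5-hydroxy-2,2-dimethyl-2H-chromene-6-carboxylate | COC(=O)c1cc(Br)c2OC(C)(C)C=Cc2c1O
F4 | step 4 | 1,5-diiodo-2,4-bis(methoxymethoxy)benzene | COCOc1cc(OCOC)c(I)cc1I
F5 | step 4 | 1-iodo-2,4-bis(methoxymethoxy)-5-(3-methylbut-2-en-1-yl)benzene | COCOc1cc(OCOC)c(CC=C(C)C)cc1I
F6 | step 5 | 8-ethynyl-2,2-dimethyl-2H-chromen-5-yl acetate | CC(=O)Oc1ccc(C#C)c2OC(C)(C)C=Cc12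
F7 | step 5 | 4-iodo-6-(3-methylbut-2-en-1-yl)-1,3-phenylene diacetate | CC(=O)Oc1cc(OC(C)=O)c(CC=C(C)C)cc1I
F8 | step 5 | 4-{[5-(acetyloxy)-2,2-dimethyl-2H-chromen-8-yl]ethynyl}-6-(3-methylbut-2-en-1-yl)-1,3-phenylene diacetate | CC(=O)Oc1cc(OC(C)=O)c(CC=C(C)C)cc1C#Cc1ccc(OC(C)=O)c2C=CC(C)(C)Oc12
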